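The oxolane C3 carbinol goes back to a ketone, the C4–CH2OH bond to a C4 enolate plus formaldehyde, and ring bond C4–C5 to an enol acetal. That acetal divides into an aryl aldehyde and a 3-aryl-lactic acid, and the dihydrobenzofuran is cut at C2–C3.
Enabling feature: in the oxolane, O1 lies between C5 (bearing the dihydrobenzofuranyl ring) and C2 (bearing the guaiacylmethyl group), and C2 adjoins oxygenated C3. O1–C2–C3 is therefore the O–Cα–C1 unit of a lactic acid and C5 a former aldehyde carbon, so the ring is the O-to-C isomer of a 2-aryl-5-benzyl-4-methylene-1,3-dioxolane.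
Ring order forward: dihydrobenzofuran (rhodium carbenoid C–H insertion), then 1,3-dioxolan-4-one (joins the two halves), then oxolan-3-one (Petasis–Ferrier rearrangement of the methylenated dioxolane).
Stereochemistry: benzofuran C2/C3 (cis) come from the chiral rhodium carboxylate and oxolane C2 from 3-methoxy-L-tyrosine. C5 follows from C2 in the rearrangement (2,5-cis), C4 from C5 in the aldol (4,5-trans), and C3 from C4 by hydroxyl-directed hydride delivery (3,4-trans).

Key step: step 13

Assumption: the dihydrobenzofuran is taken exactly as written, with the C2 aryl and C3 hydroxymethyl groups cis (2R,3R), and the (S)-configured ligand set of the rhodium catalyst is assigned to this series by analogy with simpler 2-(benzyloxy)phenyl diazoacetates; the mirror-image catalyst serves if the sense proves opposite.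
Abbreviations: ArV = 4-(benzyloxy)-3-methoxyphenyl; ArB = (2R,3R)-2-ArV-3-{[(tert-butyldimethylsilyl)oxy]methyl}-7-methoxy-2,3-dihydro-1-benzofuran-5-yl (ArV and CH2OTBS cis).

Step 1
Reactants: 1 4-(benzyloxy)-3-methoxybenzyl alcohol
Product: 2 4-(benzyloxy)-3-methoxybenzyl chloride
Conditions: SOCl2 (1.2 equiv), CH2Cl2, 0 °C; evaporate, use crude
Reagents that add atoms: thionyl chloride, O=S(Cl)Cl
Why: Deoxychlorination of an electron-rich benzylic alcohol through its chlorosulfite is fast at 0 °C, gives only gaseous by-products and does not touch the aryl benzyl ether.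

Step 2
Reactants: 2 4-(benzyloxy)-3-methoxybenzyl chloride; 3 5-iodovanillin
Product: 4 4-{[4-(benzyloxy)-3-methoxybenzyl]oxy}-3-iodo-5-methoxybenzaldehyde
Conditions: K2CO3 (1.5 equiv), DMF, rt to 40 °C
Reagents that add atoms: none
Why: Williamson ether synthesis: the formyl-acidified phenol is fully ionised by K2CO3, and the p-alkoxybenzyl chloride is reactive enough to alkylate the phenoxide despite its two ortho substituents.

Step 3
Reactants: 4 4-{[4-(benzyloxy)-3-methoxybenzyl]oxy}-3-iodo-5-methoxybenzaldehyde; 5 ethyl diazoacetate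
Product: 6 ethyl 2-(2-{[4-(benzyloxy)-3-methoxybenzyl]oxy}-5-formyl-3-methoxyphenyl)-2-diazoacetate
Conditions: Pd(PPh3)4 (5 mol %), Ag2CO3 (0.5 equiv), Et3N (1.3 equiv), toluene, rt
Reagents that add atoms: none
Why: Palladium-catalysed cross-coupling of an aryl iodide with the C–H bond of an acceptor diazo compound: oxidative addition, base-assisted palladation of the diazo carbon and reductive elimination run at room temperature faster than nitrogen loss, Ag2CO3 takes up iodide, and the non-enolisable formyl group is a spectator.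

Step 4
Reactants: 6 ethyl 2-(2-{[4-(benzyloxy)-3-methoxybenzyl]oxy}-5-formyl-3-methoxyphenyl)-2-diazoacetate
Product: 7 ethyl (2R,3S)-2-ArV-5-formyl-7-methoxy-2,3-dihydro-1-benzofuran-3-carboxylate (cis)
Conditions: Rh2(S-PTTL)4 [dirhodium tetrakis(N-phthaloyl-(S)-tert-leucinate)] (1 mol %), toluene (0.02 M), −60 °C
Reagents that add atoms: none
Why: Intramolecular 1,5-C–H insertion of a donor/acceptor rhodium carbenoid into the ArCH2–O methylene, which is activated by both the ether oxygen and the electron-rich arene; the concerted, hydride-transfer-like insertion inside the chiral pocket of the phthalimido-tert-leucinate ligands forms the C2–C3 bond and sets C2 (R) and C3 (S) together as the kinetic cis isomer, while low temperature and dilution hold back epimerisation and bimolecular carbonyl-ylide formation at the formyl group.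

Step 5
Reactants: 7 ethyl (2R,3S)-2-ArV-5-formyl-7-methoxy-2,3-dihydro-1-benzofuran-3-carboxylate
Product: 8 [(2R,3R)-2-ArV-7-methoxy-2,3-dihydro-1-benzofuran-3,5-diyl]dimethanol (cis)
Conditions: LiAlH4 (1.5 equiv), THF, −20 to 0 °C; aq. potassium sodium tartrate
Reagents that add atoms: none
Why: Hydride reduction of ester and aldehyde with LiAlH4 is faster than enolisation of the ester, so C3 keeps its geometry (its descriptor changes from S to R only because the CIP ranking of the substituent changes) and the cis relationship is locked once the acidifying carbonyl is gone.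

Step 6
Reactants: 8 [(2R,3R)-2-ArV-7-methoxy-2,3-dihydro-1-benzofuran-3,5-diyl]dimethanol
Product: 9 (2R,3R)-2-ArV-3-(hydroxymethyl)-7-methoxy-2,3-dihydro-1-benzofuran-5-carbaldehyde
Conditions: activated MnO2 (15 equiv), CH2Cl2, rt
Reagents that add atoms: none
Why: Chemoselective MnO2 oxidation: only the benzylic alcohol on the electron-rich ring is oxidised, the homobenzylic primary alcohol at C3 is inert, and the neutral heterogeneous medium leaves both stereocentres alone.

Step 7
Reactants: 9 (2R,3R)-2-ArV-3-(hydroxymethyl)-7-methoxy-2,3-dihydro-1-benzofuran-5-carbaldehyde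
Product: 10 ArB-carbaldehyde, i.e. (2R,3R)-2-ArV-3-{[(tert-butyldimethylsilyl)oxy]methyl}-7-methoxy-2,3-dihydro-1-benzofuran-5-carbaldehyde
Conditions: TBSCl (1.2 equiv), imidazole (2 equiv), CH2Cl2, 0 °C to rt
Reagents that add atoms: tert-butyldimethylsilyl chloride, CC(C)(C)[Si](C)(C)Cl
Why: Imidazole-promoted silylation of a primary alcohol; the TBS ether withstands the Lewis acids, Cp2TiMe2, LiN(iPr)2 and borohydride to come and is orthogonal to the benzyl ethers.

Step 8
Reactants: 11 3-methoxy-L-tyrosine
Product: 14 O-benzyl-3-methoxy-L-tyrosine, via copper chelate 12 (not isolated), via O-benzylated copper chelate 13 (not isolated)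
Conditions: CuSO4·5H2O (0.5 equiv), NaOH (2 equiv), H2O–MeOH, rt; BnBr (1.1 equiv), rt; then 1 M HCl
Reagents that add atoms: benzyl bromide, BrCc1ccccc1
Why: Chelation of the amino acid function to divalent copper masks nitrogen and carboxylate, so the Williamson alkylation takes place only at the phenoxide, and acid then releases the amino acid with the stereocentre untouched.

Step 9
Reactants: 14 O-benzyl-3-methoxy-L-tyrosine
Product: 15 (S)-3-ArV-2-hydroxypropanoic acid
Conditions: NaNO2 (1.5 equiv), 1 M H2SO4, 1,4-dioxane–H2O, 0 °C to rt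
Reagents that add atoms: water, O
Why: Diazotisation–hydrolysis of an α-amino acid: the neighbouring carboxylate displaces nitrogen and water then opens the strained ring so formed, two inversions that add up to retention, so the (S) centre that becomes oxolane C2 comes straight from the chiral pool, and the benzyl ether keeps the arene from being nitrosated as a free phenol would be.

Step 10
Reactants: 15 (S)-3-ArV-2-hydroxypropanoic acid
Product: 16 trimethylsilyl (S)-3-ArV-2-[(trimethylsilyl)oxy]propanoate
Conditions: (Me3Si)2NH (1.5 equiv), CH2Cl2, rt; evaporate, use crude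
Reagents that add atoms: hexamethyldisilazane, C[Si](C)(C)N[Si](C)(C)C
Why: Silylation of both acidic OH groups with hexamethyldisilazane releases only ammonia and gives the neutral partner needed for aprotic acetalisation.

Step 11
Reactants: 10 ArB-carbaldehyde; 16 trimethylsilyl (S)-3-ArV-2-[(trimethylsilyl)oxy]propanoate
Product: 17 (2S,5S)-2-ArB-5-(ArV-methyl)-1,3-dioxolan-4-one (2,5-cis)
Conditions: TMSOTf (20 mol %), 2,6-di-tert-butyl-4-methylpyridine (5 mol %), CH2Cl2, −78 °C; pyridine quench
Reagents that add atoms: none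
Why: TMSOTf-catalysed silyl-transfer acetalisation, driven by formation of hexamethyldisiloxane, works at −78 °C without free Brønsted acid so that the TBS ether and the cis-dihydrobenzofuran survive; ring closure places the new acetal carbon C2 (S) cis to the C5 benzyl group, the kinetically and thermodynamically preferred arrangement of 2,5-disubstituted dioxolanones, and chromatography here removes the diastereomer that stems from the minor enantiomer of 10.

Step 12
Reactants: 17 (2S,5S)-2-ArB-5-(ArV-methyl)-1,3-dioxolan-4-one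
Product: 18 (2S,5S)-2-ArB-5-(ArV-methyl)-4-methylidene-1,3-dioxolane (2,5-cis)
Conditions: Cp2TiMe2 (2.5 equiv), toluene, 65 °C, dark; filtration through basic alumina
Reagents that add atoms: Cp2TiMe2, C[Ti](C)(C1C=CC=C1)C1C=CC=C1
Why: Petasis methylenation: thermolysis of Cp2TiMe2 gives Cp2Ti=CH2, which converts the lactone carbonyl into the exocyclic enol ether by [2+2] cycloaddition and cycloreversion under non-basic, non-acidic conditions, so neither the α-centre C5 nor the acetal centre C2 is disturbed.

Step 13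
Reactants: 18 (2S,5S)-2-ArB-5-(ArV-methyl)-4-methylidene-1,3-dioxolane
Product: 20 (2S,5S)-2-(ArV-methyl)-5-ArB-oxolan-3-one (2,5-cis), via aluminium enolate oxocarbenium ion pair 19 (not isolated)
Conditions: Me2AlCl (1.5 equiv), CH2Cl2, −78 °C, short contact time; then aq. NaHCO3
Reagents that add atoms: none
Why: Me2AlCl coordinates the enol-ether oxygen O3 and breaks the O3–C2 acetal bond, which is easy because the cation is stabilised by O1 and by the para-oxygenated dihydrobenzofuranyl ring; the result is ion pair 19, an aluminium enolate held to an (E)-aryl oxocarbenium ion through O1 and the lactate carbon. The enolate methylene carbon then bonds to the oxocarbenium carbon, making C4–C5 and the oxolan-3-one; this is the Petasis–Ferrier rearrangement, known with alkylaluminium Lewis acids for 2-substituted 4-methylene-1,3-dioxolanes and for the homologous 1,3-dioxanes. The closure is formally 5-(enolendo)-endo-trig, awkward for a concerted attack but reached stepwise within a contact ion pair whose cationic carbon is strongly electrophilic and whose tether is only three atoms (C3, C2, O1) long. The one new stereocentre, C5, is controlled by the untouched lactate centre C2: in the envelope transition state the aryl group of the (E)-oxocarbenium ion and the C2 benzyl group both lie pseudo-equatorial, which should give the 2,5-cis ketone (2S,5S), also the more stable epimer. The step needs C-alkylation by the enolate ahead of six-membered oxa-Pictet–Spengler capture by the methoxy-activated C6 position of the benzyl arene and ahead of ionisation of the benzofuran C2–O bond; the anionic enolate is generated next to the cation and is by far the better nucleophile, O-recombination only regenerates 18, and −78 °C keeps the aryl ether bonds intact.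

Step 14
Reactants: 20 (2S,5S)-2-(ArV-methyl)-5-ArB-oxolan-3-one
Product: 22 (2S,4R,5S)-2-(ArV-methyl)-5-ArB-4-(hydroxymethyl)oxolan-3-one, via lithium enolate 21 (not isolated)
Conditions: LiN(iPr)2 (LDA, 1.1 equiv), THF, −78 °C; monomeric CH2O in THF, −78 °C; AcOH quench at −78 °C
Reagents that add atoms: formaldehyde, C=O
Why: Kinetic deprotonation with LDA takes a proton from the unhindered C4 methylene instead of the tertiary, oxygen-bearing C2–H, the C5–O1 bond lies near the nodal plane of the endocyclic enolate so β-elimination is slow at −78 °C, and the aldol addition to formaldehyde occurs on the face opposite the C5 aryl and C2 benzyl groups, which sets C4 (R) trans to the aryl group, also the more stable epimer.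

Step 15
Reactants: 22 (2S,4R,5S)-2-(ArV-methyl)-5-ArB-4-(hydroxymethyl)oxolan-3-one
Product: 24 (2S,3S,4S,5S)-2-(ArV-methyl)-5-ArB-4-(hydroxymethyl)oxolan-3-ol, via alkoxydiacetoxyborohydride 23 (not isolated)
Conditions: Me4NBH(OAc)3 (5 equiv), MeCN–AcOH (1:1), −30 to −20 °C
Reagents that add atoms: none
Why: Evans–Saksena hydroxyl-directed reduction: the C4 hydroxymethyl group replaces one acetate on boron and the tethered hydride reaches the C3 carbonyl only from the face that carries this group, so the new hydroxyl at C3 (S) ends up trans to C4–CH2OH and cis to the C2 benzyl group, while the untethered reagent does not reduce ketones on its own.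

Step 16
Reactants: 24 (2S,3S,4S,5S)-2-(ArV-methyl)-5-ArB-4-(hydroxymethyl)oxolan-3-ol
Product: 25 bis(O-benzyl) ether of the target, (2S,3S,4S,5S)-2-(ArV-methyl)-5-[(2R,3R)-2-ArV-3-(hydroxymethyl)-7-methoxy-2,3-dihydro-1-benzofuran-5-yl]-4-(hydroxymethyl)oxolan-3-ol
Conditions: Bu4NF (1.5 equiv), AcOH (1.5 equiv), THF, 0 °C to rt
Reagents that add atoms: none
Why: Fluoride-mediated desilylation buffered with acetic acid frees the primary alcohol under near-neutral conditions, and it is placed before debenzylation so that no free p-hydroxyphenyl group, which could open the cis-dihydrobenzofuran through a quinone methide, ever meets a basic reagent.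

Step 17
Reactants: 25 bis(O-benzyl) ether of the target
Product: 26 CNP0179668.1, (2S,3S,4S,5S)-2-(4-hydroxy-3-methoxybenzyl)-5-[(2R,3R)-2-(4-hydroxy-3-methoxyphenyl)-3-(hydroxymethyl)-7-methoxy-2,3-dihydro-1-benzofuran-5-yl]-4-(hydroxymethyl)oxolan-3-ol
Conditions: H2 (1 atm), 10% Pd/C, EtOAc–EtOH, rt, stopped at full conversion
Reagents that add atoms: none
Why: Catalytic hydrogenolysis: phenolic benzyl ethers are cleaved over Pd/C at 1 atm much faster than the secondary, ring-held benzylic C–O bonds at oxolane C5 and benzofuran C2, and the neutral medium leaves all six stereocentres untouched.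

Compound list
1 | 4-(benzyloxy)-3-methoxybenzyl alcohol | COc1cc(CO)ccc1OCc1ccccc1 | starting material
2 | 4-(benzyloxy)-3-methoxybenzyl chloride | COc1cc(CCl)ccc1OCc1ccccc1 | intermediate
3 | 5-iodovanillin (4-hydroxy-3-iodo-5-methoxybenzaldehyde) | COc1cc(C=O)cc(I)c1O | starting material
4 | 4-{[4-(benzyloxy)-3-methoxybenzyl]oxy}-3-iodo-5-methoxybenzaldehyde | COc1cc(C=O)cc(I)c1OCc1ccc(OCc2ccccc2)c(OC)c1 | intermediate
5 | ethyl diazoacetate | CCOC(=O)C=[N+]=[N-] | starting material
6 | ethyl 2-(2-{[4-(benzyloxy)-3-methoxybenzyl]oxy}-5-formyl-3-methoxyphenyl)-2-diazoacetate | CCOC(=O)C(=[N+]=[N-])c1cc(C=O)cc(OC)c1OCc1ccc(OCc2ccccc2)c(OC)c1 | intermediate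
7 | ethyl (2R,3S)-2-[4-(benzyloxy)-3-methoxyphenyl]-5-formyl-7-methoxy-2,3-dihydro-1-benzofuran-3-carboxylate (cis) | O=Cc1cc(OC)c2c(c1)[C@H](C(=O)OCC)[C@H](c1ccc(OCc3ccccc3)c(OC)c1)O2 | intermediate
8 | {(2R,3R)-2-[4-(benzyloxy)-3-methoxyphenyl]-7-methoxy-2,3-dihydro-1-benzofuran-3,5-diyl}dimethanol (cis) | OCc1cc(OC)c2c(c1)[C@H](CO)[C@H](c1ccc(OCc3ccccc3)c(OC)c1)O2 | intermediate
9 | (2R,3R)-2-[4-(benzyloxy)-3-methoxyphenyl]-3-(hydroxymethyl)-7-methoxy-2,3-dihydro-1-benzofuran-5-carbaldehyde | O=Cc1cc(OC)c2c(c1)[C@H](CO)[C@H](c1ccc(OCc3ccccc3)c(OC)c1)O2 | intermediate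
10 | (2R,3R)-2-[4-(benzyloxy)-3-methoxyphenyl]-3-{[(tert-butyldimethylsilyl)oxy]methyl}-7-methoxy-2,3-dihydro-1-benzofuran-5-carbaldehyde | O=Cc1cc(OC)c2c(c1)[C@H](CO[Si](C)(C)C(C)(C)C)[C@H](c1ccc(OCc3ccccc3)c(OC)c1)O2 | intermediate
11 | 3-methoxy-L-tyrosine | COc1cc(C[C@H](N)C(=O)O)ccc1O | starting material
12 | copper bis(3-methoxy-L-tyrosinate) chelate (formed in the flask) | [Cu+2].COc1cc(C[C@H](N)C(=O)[O-])ccc1O.COc1cc(C[C@H](N)C(=O)[O-])ccc1O | intermediate
13 | copper bis(O-benzyl-3-methoxy-L-tyrosinate) chelate (formed in the flask) | [Cu+2].COc1cc(C[C@H](N)C(=O)[O-])ccc1OCc1ccccc1.COc1cc(C[C@H](N)C(=O)[O-])ccc1OCc1ccccc1 | intermediate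
14 | O-benzyl-3-methoxy-L-tyrosine | COc1cc(C[C@H](N)C(=O)O)ccc1OCc1ccccc1 | intermediate
15 | (S)-3-[4-(benzyloxy)-3-methoxyphenyl]-2-hydroxypropanoic acid | COc1cc(C[C@H](O)C(=O)O)ccc1OCc1ccccc1 | intermediate
16 | trimethylsilyl (S)-3-[4-(benzyloxy)-3-methoxyphenyl]-2-[(trimethylsilyl)oxy]propanoate | COc1cc(C[C@H](O[Si](C)(C)C)C(=O)O[Si](C)(C)C)ccc1OCc1ccccc1 | intermediate
17 | (2S,5S)-2-ArB-5-[4-(benzyloxy)-3-methoxybenzyl]-1,3-dioxolan-4-one (2,5-cis) | O=C1O[C@@H](c2cc(OC)c3c(c2)[C@H](CO[Si](C)(C)C(C)(C)C)[C@H](c2ccc(OCc4ccccc4)c(OC)c2)O3)O[C@H]1Cc1ccc(OCc2ccccc2)c(OC)c1 | intermediate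
18 | (2S,5S)-2-ArB-5-[4-(benzyloxy)-3-methoxybenzyl]-4-methylidene-1,3-dioxolane (2,5-cis) | C=C1O[C@@H](c2cc(OC)c3c(c2)[C@H](CO[Si](C)(C)C(C)(C)C)[C@H](c2ccc(OCc4ccccc4)c(OC)c2)O3)O[C@H]1Cc1ccc(OCc2ccccc2)c(OC)c1 | intermediate
19 | ring-opened ion pair: chlorodimethylaluminate enolate of the (S)-3-oxy-4-ArV-butan-2-one unit, joined through that oxygen to the ArB-CH=O+ oxocarbenium carbon (formed in the flask) | C=C(O[Al-](C)(C)Cl)[C@H](Cc1ccc(OCc2ccccc2)c(OC)c1)[O+]=Cc1cc(OC)c2c(c1)[C@H](CO[Si](C)(C)C(C)(C)C)[C@H](c1ccc(OCc3ccccc3)c(OC)c1)O2 | intermediate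
20 | (2S,5S)-2-[4-(benzyloxy)-3-methoxybenzyl]-5-ArB-oxolan-3-one (2,5-cis) | COc1cc(C[C@@H]2O[C@H](c3cc(OC)c4c(c3)[C@H](CO[Si](C)(C)C(C)(C)C)[C@H](c3ccc(OCc5ccccc5)c(OC)c3)O4)CC2=O)ccc1OCc1ccccc1 | intermediate
21 | lithium C3=C4 enolate of 20 (formed in the flask) | COc1cc(C[C@@H]2O[C@H](c3cc(OC)c4c(c3)[C@H](CO[Si](C)(C)C(C)(C)C)[C@H](c3ccc(OCc5ccccc5)c(OC)c3)O4)C=C2O[Li])ccc1OCc1ccccc1 | intermediate
22 | (2S,4R,5S)-2-[4-(benzyloxy)-3-methoxybenzyl]-5-ArB-4-(hydroxymethyl)oxolan-3-one | COc1cc(C[C@@H]2O[C@H](c3cc(OC)c4c(c3)[C@H](CO[Si](C)(C)C(C)(C)C)[C@H](c3ccc(OCc5ccccc5)c(OC)c3)O4)[C@@H](CO)C2=O)ccc1OCc1ccccc1 | intermediate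
23 | tetramethylammonium diacetoxy(alkoxy)borohydride of 22, boron on the C4-CH2O oxygen (formed in the flask) | COc1cc(C[C@@H]2O[C@H](c3cc(OC)c4c(c3)[C@H](CO[Si](C)(C)C(C)(C)C)[C@H](c3ccc(OCc5ccccc5)c(OC)c3)O4)[C@@H](CO[BH-](OC(C)=O)OC(C)=O)C2=O)ccc1OCc1ccccc1.C[N+](C)(C)C | intermediate
24 | (2S,3S,4S,5S)-2-[4-(benzyloxy)-3-methoxybenzyl]-5-ArB-4-(hydroxymethyl)oxolan-3-ol | COc1cc(C[C@@H]2O[C@H](c3cc(OC)c4c(c3)[C@H](CO[Si](C)(C)C(C)(C)C)[C@H](c3ccc(OCc5ccccc5)c(OC)c3)O4)[C@@H](CO)[C@@H]2O)ccc1OCc1ccccc1 | intermediate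
25 | (2S,3S,4S,5S)-2-[4-(benzyloxy)-3-methoxybenzyl]-5-{(2R,3R)-2-[4-(benzyloxy)-3-methoxyphenyl]-3-(hydroxymethyl)-7-methoxy-2,3-dihydro-1-benzofuran-5-yl}-4-(hydroxymethyl)oxolan-3-ol | COc1cc(C[C@@H]2O[C@H](c3cc(OC)c4c(c3)[C@H](CO)[C@H](c3ccc(OCc5ccccc5)c(OC)c3)O4)[C@@H](CO)[C@@H]2O)ccc1OCc1ccccc1 | intermediate
26 | CNP0179668.1, (2S,3S,4S,5S)-2-(4-hydroxy-3-methoxybenzyl)-5-[(2R,3R)-2-(4-hydroxy-3-methoxyphenyl)-3-(hydroxymethyl)-7-methoxy-2,3-dihydro-1-benzofuran-5-yl]-4-(hydroxymethyl)oxolan-3-ol | COc1cc(C[C@@H]2O[C@H](c3cc(OC)c4c(c3)[C@H](CO)[C@H](c3ccc(O)c(OC)c3)O4)[C@@H](CO)[C@@H]2O)ccc1O | target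

Total step count: 17. Longest linear sequence: 14 steps (steps 1–7, then 11–17). The lactic acid branch (steps 8–10) is three steps and joins at step 11.

Steps most likely to fail

1. Step 13.
What may go wrong: electrophilic capture of the oxocarbenium carbon by the methoxy-activated ring of the neighbouring benzyl group. The Lewis acid may also ionise the benzylic C2–O bond of the dihydrobenzofuran, with cis-to-trans drift. The ketone may decay (enolisation, epimerisation at C2, ring opening) while it sits on the chloroaluminium centre.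
Fallback: the reductive form of the same O-to-C shift, followed by re-oxidation. It sets out from 18. iBu3Al (toluene, −78 to 0 °C), a milder, chloride-free Lewis acid with direct precedent on 4-methylene-1,3-dioxolanes, promotes the rearrangement. It at once reduces the aluminium-bound carbonyl by β-hydride transfer from the open face, so the sensitive ketone never accumulates. This should give (2S,3S,5S)-2-(ArV-methyl)-5-ArB-oxolan-3-ol F1. Dess–Martin periodinane (NaHCO3-buffered, CH2Cl2) then oxidises it, and the route is rejoined at 20.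

2. Step 14.
What may go wrong: incomplete regiocontrol in the deprotonation, loss of formaldehyde by retro-aldol reaction or dehydration of the lithium aldolate, ring opening by β-elimination of O1 if the enolate warms, and repeated hydroxymethylation.
Fallback: the carbon–carbon bond formation is moved from a basic lithium aldol to a Lewis-acid Mukaiyama aldol on an isolated enol silane. It sets out from 20. The kinetic enolate is trapped (LiN(iPr)2, TMSCl, THF, −78 °C) as the 3-(trimethylsilyloxy)-2,5-dihydrofuran F2, whose regiochemistry can be checked and which can be purified. Aqueous formaldehyde with Yb(OTf)3 (10 mol %) in THF–H2O at rt then adds on the same open face under nearly neutral conditions. The route is rejoined at 22.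

3. Step 3.
What may go wrong: slow coupling next to the bulky ortho ether, so that nitrogen loss from the palladium-bound diazo compound (carbene migratory insertion, dimerisation) overtakes reductive elimination.
Fallback: the carbon framework and the diazo group are installed separately. It sets out from 4. A Migita–Kosugi–Stille-type coupling with ethyl (tributylstannyl)acetate (PdCl2[P(o-tol)3]2, ZnBr2, DMF, 80 °C), which tolerates the free aldehyde, should give ethyl 2-(2-{[4-(benzyloxy)-3-methoxybenzyl]oxy}-5-formyl-3-methoxyphenyl)acetate F3. Regitz diazo transfer (4-acetamidobenzenesulfonyl azide, DBU, MeCN, 0 °C to rt) then rejoins the route at 6.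

Further compounds
F1 | step 13 | (2S,3S,5S)-2-[4-(benzyloxy)-3-methoxybenzyl]-5-ArB-oxolan-3-ol | COc1cc(C[C@@H]2O[C@H](c3cc(OC)c4c(c3)[C@H](CO[Si](C)(C)C(C)(C)C)[C@H](c3ccc(OCc5ccccc5)c(OC)c3)O4)C[C@@H]2O)ccc1OCc1ccccc1
F2 | step 14 | (2S,5S)-2-[4-(benzyloxy)-3-methoxybenzyl]-5-ArB-3-[(trimethylsilyl)oxy]-2,5-dihydrofuran | COc1cc(C[C@@H]2O[C@H](c3cc(OC)c4c(c3)[C@H](CO[Si](C)(C)C(C)(C)C)[C@H](c3ccc(OCc5ccccc5)c(OC)c3)O4)C=C2O[Si](C)(C)C)ccc1OCc1ccccc1
F3 | step 3 | ethyl 2-(2-{[4-(benzyloxy)-3-methoxybenzyl]oxy}-5-formyl-3-methoxyphenyl)acetate | CCOC(=O)Cc1cc(C=O)cc(OC)c1OCc1ccc(OCc2ccccc2)c(OC)c1
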